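**Strategy**

1. With the phenols of rings B and C masked as triisopropylsilyl ethers, ring A is cut at two C–C bonds, C1–C2 and C5–C6 (C1 = aroyl-bearing carbon). This gives a four-carbon 1,3-dioxygenated diene (C2 to C5) and an aryl ethynyl ketone (C6, C1 and the carbonyl).
2. The enabling feature: in ring A, C2(OH)–C3(H)–C4(OMe)–C5(alkyl) has the oxidation pattern of the O-methyl enol ether of a γ-alkylated acetoacetate, and C6(H)–C1(aroyl) is an ynone. The hydroxyl ortho and the methoxy para to the carbonyl match the polarity of both partners.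
3. The diene is cut further at the bond between C5 and the propyl chain (acetoacetate dianion plus 3-arylpropyl iodide). The ynone is cut at the carbinol–alkyne bond (4-hydroxybenzaldehyde plus ethynyl Grignard reagent).
4. Forward: rings B and C are bought. The chain of fragment 1 is joined to acetoacetate, the ketone is O-methylated, and the ester is turned into the silyl ketene acetal. Ring A is formed last by cycloaddition and aromatization, then both silyl ethers are removed.
5. Stereochemistry: the target has no stereocenter. The enol ether geometries and the two sp3 centers of the cycloadduct are erased on aromatization.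

Key step: step 10

Remark: ethynylmagnesium bromide is taken as the commercial THF solution. The lithium dienolate, the vinylketene acetal and the cycloadduct are isomer mixtures and are drawn without stereodescriptors; aromatization removes every such element.

**Route**

Step 1
Reactants: 1 methyl 3-(4-hydroxyphenyl)propanoate
Product: 2 methyl 3-[4-(triisopropylsilyloxy)phenyl]propanoate
Conditions: TIPSCl, imidazole, DMF, rt
Reagents that add atoms: triisopropylsilyl chloride (TIPSCl), CC(C)[Si](Cl)(C(C)C)C(C)C
Why: Imidazole-promoted silylation of the phenol gives a hindered aryl silyl ether that should withstand the hydride, carbanion, dilute acid and amide base used later.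

Step 2
Reactants: 2 methyl 3-[4-(triisopropylsilyloxy)phenyl]propanoate
Product: 3 3-[4-(triisopropylsilyloxy)phenyl]propan-1-ol
Conditions: LiAlH4, THF, 0 °C; Na2SO4·10H2O quench
Reagents that add atoms: none
Why: Hydride reduction of the methyl ester by LiAlH4 gives the primary alcohol, the hindered aryl silyl ether being inert to hydride at 0 °C and the neutral sulfate quench avoiding base-induced desilylation.

Step 3
Reactants: 3 3-[4-(triisopropylsilyloxy)phenyl]propan-1-ol
Product: 4 1-(3-iodopropyl)-4-(triisopropylsilyloxy)benzene (fragment 1)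
Conditions: I2, PPh3, imidazole, CH2Cl2, 0 °C to rt
Reagents that add atoms: iodine, II
Why: Appel-type (Garegg–Samuelsson) iodination, in which the alkoxyphosphonium salt is displaced by iodide in an SN2 reaction at the unhindered primary carbon under nearly neutral conditions.

Step 4
Reactants: 5 methyl acetoacetate; 4 1-(3-iodopropyl)-4-(triisopropylsilyloxy)benzene
Product: 7 methyl 3-oxo-7-[4-(triisopropylsilyloxy)phenyl]heptanoate, via acetoacetate dianion 6 (not isolated)
Conditions: 5, NaH, THF, 0 °C; n-BuLi, 0 °C; then 4, 0 °C to rt; aq NH4Cl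
Reagents that add atoms: none
Why: Weiler dianion alkylation, in which the terminal (γ) carbanion of the 1,3-dianion is the more basic and more nucleophilic site and displaces the primary iodide in an SN2 reaction while the stabilized β-keto ester enolate stays untouched until work-up.

Step 5
Reactants: 7 methyl 3-oxo-7-[4-(triisopropylsilyloxy)phenyl]heptanoate
Product: 9 methyl (E)-3-methoxy-7-[4-(triisopropylsilyloxy)phenyl]hept-2-enoate, via dimethyl ketal 8 (not isolated)
Conditions: HC(OMe)3, cat. H2SO4, MeOH, rt to 50 °C; then NaHCO3
Reagents that add atoms: trimethyl orthoformate, COC(OC)OC; methanol (solvent), CO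
Why: Acid-catalysed ketalization by the orthoformate followed by loss of methanol toward the ester gives the conjugated β-methoxy enoate, the E isomer (methoxy trans to the ester) being the thermodynamically preferred and usual product of this standard enol ether synthesis.

Step 6
Reactants: 10 4-hydroxybenzaldehyde
Product: 11 4-(triisopropylsilyloxy)benzaldehyde
Conditions: TIPSCl, imidazole, DMF, rt
Reagents that add atoms: triisopropylsilyl chloride (TIPSCl), CC(C)[Si](Cl)(C(C)C)C(C)C
Why: Imidazole-promoted silylation of the phenol removes the acidic proton before the Grignard addition and installs the same protecting group as on fragment 1, so one final operation frees both phenols.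

Step 7
Reactants: 11 4-(triisopropylsilyloxy)benzaldehyde; 12 ethynylmagnesium bromide
Product: 13 rac-1-[4-(triisopropylsilyloxy)phenyl]prop-2-yn-1-ol
Conditions: HC≡CMgBr in THF, 0 °C; aq NH4Cl
Reagents that add atoms: none
Why: 1,2-Addition of the alkynyl Grignard reagent to the aldehyde, the new carbinol stereocenter being formed racemic and removed again by the oxidation in step 8.

Step 8
Reactants: 13 rac-1-[4-(triisopropylsilyloxy)phenyl]prop-2-yn-1-ol
Product: 14 1-[4-(triisopropylsilyloxy)phenyl]prop-2-yn-1-one (fragment 3)
Conditions: activated MnO2, CH2Cl2, rt; used soon after filtration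
Reagents that add atoms: none
Why: Heterogeneous MnO2 oxidation is selective for the activated benzylic and propargylic alcohol and gives the ynone under neutral conditions that leave the terminal alkyne and the silyl ether intact.

Step 9
Reactants: 9 methyl (E)-3-methoxy-7-[4-(triisopropylsilyloxy)phenyl]hept-2-enoate
Product: 16 1,3-dimethoxy-1-(trimethylsilyloxy)-7-[4-(triisopropylsilyloxy)phenyl]hepta-1,3-diene (fragment 2), via lithium dienolate 15 (not isolated)
Conditions: LiN(i-Pr)2, THF, −78 °C; TMSCl, −78 °C to rt; evaporation, dry hexane, filtration under Ar; used crude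
Reagents that add atoms: chlorotrimethylsilane (TMSCl), C[Si](C)(C)Cl
Why: Kinetic γ-deprotonation of the (E)-β-methoxy enoate, whose γ-CH2 lies syn to the ester carbonyl and whose C2 carries no sp3 hydrogen, gives the extended dienolate, which the hard silyl chloride traps on oxygen as the vinylketene acetal (Brassard-type diene synthesis).

Step 10
Reactants: 16 1,3-dimethoxy-1-(trimethylsilyloxy)-7-[4-(triisopropylsilyloxy)phenyl]hepta-1,3-diene; 14 1-[4-(triisopropylsilyloxy)phenyl]prop-2-yn-1-one
Product: 18 {2-hydroxy-4-methoxy-5-[3-(4-(triisopropylsilyloxy)phenyl)propyl]phenyl}[4-(triisopropylsilyloxy)phenyl]methanone, via cyclohexadiene cycloadduct 17 (not isolated)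
Conditions: toluene, rt to 50 °C, 16 in slight excess; then 1 M aq HCl, THF, rt
Reagents that add atoms: none
Why: Diene 16, made electron-rich by its two donor oxygens at C1 and C3, adds to the electron-poor terminal ynone 14 in a normal-electron-demand (4+2) cycloaddition, either concerted and asynchronous or stepwise by vinylogous Mukaiyama–Michael addition followed by closure of the allenolate onto the ketene acetal carbon, both paths giving cyclohexadiene 17. The closest known reaction type is the Diels–Alder benzannulation of Brassard-type and Danishefsky-type 1-alkoxy-1-silyloxy-1,3-dienes with acetylenic ketones and esters, followed by aromatization. Ring A is closed as a six-membered carbocycle by this cycloaddition, the alkyl-bearing diene terminus C4 bonding to the terminal alkyne carbon and the ketene acetal carbon C1 to the aroyl-bearing alkyne carbon. No stereocenter survives, because the ketal carbon and the alkyl-bearing sp3 carbon of 17 are both flattened on aromatization, so the diene geometry and the facial selectivity are irrelevant. The step needs this single regiochemistry, which the matched polarization secures (largest HOMO coefficient at C4 of the 1,3-dioxygenated diene, largest LUMO coefficient at the unhindered β-carbon of the ynone), and it needs the ketal to collapse with loss of methanol and not of silanol, which the aqueous acid secures by cleaving the O–Si bond first so that the hemiketal expels methanol and the dienone tautomerizes to the phenol. Aromatization and the hydrogen bond from the new phenol to the aroyl carbonyl make the sequence irreversible, and the aryl triisopropylsilyl ethers are stable to the brief dilute acid.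

Step 11
Reactants: 18 {2-hydroxy-4-methoxy-5-[3-(4-(triisopropylsilyloxy)phenyl)propyl]phenyl}[4-(triisopropylsilyloxy)phenyl]methanone
Product: 19 (4-hydroxyphenyl){2-hydroxy-5-[3-(4-hydroxyphenyl)propyl]-4-methoxyphenyl}methanone (target CNP0209225.0)
Conditions: Bu4NF, AcOH, THF, 0 °C
Reagents that add atoms: none
Why: Fluoride-induced cleavage of both aryl silyl ethers is driven by the strong Si–F bond, with acetic acid buffering the liberated phenoxides so that the benzophenone and the methyl ether are untouched.

**Compound list**

1 | methyl 3-(4-hydroxyphenyl)propanoate | COC(=O)CCc1ccc(O)cc1 | starting material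
2 | methyl 3-[4-(triisopropylsilyloxy)phenyl]propanoate | COC(=O)CCc1ccc(O[Si](C(C)C)(C(C)C)C(C)C)cc1 | intermediate
3 | 3-[4-(triisopropylsilyloxy)phenyl]propan-1-ol | OCCCc1ccc(O[Si](C(C)C)(C(C)C)C(C)C)cc1 | intermediate
4 | 1-(3-iodopropyl)-4-(triisopropylsilyloxy)benzene (fragment 1) | ICCCc1ccc(O[Si](C(C)C)(C(C)C)C(C)C)cc1 | intermediate
5 | methyl acetoacetate | COC(=O)CC(C)=O | starting material
6 | sodium lithium dianion of methyl acetoacetate (1-methoxybuta-1,3-diene-1,3-diolate; not isolated) | [Li+].[Na+].COC([O-])=CC([O-])=C | intermediate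
7 | methyl 3-oxo-7-[4-(triisopropylsilyloxy)phenyl]heptanoate | COC(=O)CC(=O)CCCCc1ccc(O[Si](C(C)C)(C(C)C)C(C)C)cc1 | intermediate
8 | methyl 3,3-dimethoxy-7-[4-(triisopropylsilyloxy)phenyl]heptanoate (dimethyl ketal; not isolated) | COC(=O)CC(OC)(OC)CCCCc1ccc(O[Si](C(C)C)(C(C)C)C(C)C)cc1 | intermediate
9 | methyl (E)-3-methoxy-7-[4-(triisopropylsilyloxy)phenyl]hept-2-enoate | COC(=O)/C=C(/OC)CCCCc1ccc(O[Si](C(C)C)(C(C)C)C(C)C)cc1 | intermediate
10 | 4-hydroxybenzaldehyde | O=Cc1ccc(O)cc1 | starting material
11 | 4-(triisopropylsilyloxy)benzaldehyde | O=Cc1ccc(O[Si](C(C)C)(C(C)C)C(C)C)cc1 | intermediate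
12 | ethynylmagnesium bromide | C#C[Mg]Br | starting material
13 | rac-1-[4-(triisopropylsilyloxy)phenyl]prop-2-yn-1-ol | C#CC(O)c1ccc(O[Si](C(C)C)(C(C)C)C(C)C)cc1 | intermediate
14 | 1-[4-(triisopropylsilyloxy)phenyl]prop-2-yn-1-one (fragment 3) | C#CC(=O)c1ccc(O[Si](C(C)C)(C(C)C)C(C)C)cc1 | intermediate
15 | lithium 1,3-dimethoxy-7-[4-(triisopropylsilyloxy)phenyl]hepta-1,3-dien-1-olate (dienolate of 9, geometric mixture; not isolated) | [Li+].COC([O-])=CC(OC)=CCCCc1ccc(O[Si](C(C)C)(C(C)C)C(C)C)cc1 | intermediate
16 | 1,3-dimethoxy-1-(trimethylsilyloxy)-7-[4-(triisopropylsilyloxy)phenyl]hepta-1,3-diene (fragment 2, geometric mixture) | COC(O[Si](C)(C)C)=CC(OC)=CCCCc1ccc(O[Si](C(C)C)(C(C)C)C(C)C)cc1 | intermediate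
17 | [4,6-dimethoxy-3-{3-[4-(triisopropylsilyloxy)phenyl]propyl}-6-(trimethylsilyloxy)cyclohexa-1,4-dien-1-yl][4-(triisopropylsilyloxy)phenyl]methanone (cycloadduct, diastereomer mixture; not isolated) | COC1=CC(OC)(O[Si](C)(C)C)C(C(=O)c2ccc(O[Si](C(C)C)(C(C)C)C(C)C)cc2)=CC1CCCc1ccc(O[Si](C(C)C)(C(C)C)C(C)C)cc1 | intermediate
18 | {2-hydroxy-4-methoxy-5-[3-(4-(triisopropylsilyloxy)phenyl)propyl]phenyl}[4-(triisopropylsilyloxy)phenyl]methanone | COc1cc(O)c(C(=O)c2ccc(O[Si](C(C)C)(C(C)C)C(C)C)cc2)cc1CCCc1ccc(O[Si](C(C)C)(C(C)C)C(C)C)cc1 | intermediate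
19 | (4-hydroxyphenyl){2-hydroxy-5-[3-(4-hydroxyphenyl)propyl]-4-methoxyphenyl}methanone (CNP0209225.0) | COc1cc(O)c(C(=O)c2ccc(O)cc2)cc1CCCc1ccc(O)cc1 | target

**Step count and risks**

Total step count: 11. Longest linear sequence: 8 steps (steps 1, 2, 3, 4, 5, 9, 10, 11, from compound 1 to 19). The ynone branch (steps 6 to 8) joins at step 10.

Most likely to fail, most serious first:

Step 10 (cycloaddition and aromatization). The ynone may polymerize or be consumed by Michael addition without ring closure. The diene may lose its trimethylsilyl group before it reacts. The ketal may collapse with loss of silanol, so that the oxygen next to the ketone stays methylated. Fallback, from iodide 4 back to 18: ring A is bought preformed and the side chain is attached by cross-coupling. Commercial (4-bromophenoxy)triisopropylsilane is converted with Mg in THF into 4-(triisopropylsilyloxy)phenylmagnesium bromide F1. F1 is added at 0 °C to commercial 5-bromo-2-hydroxy-4-methoxybenzaldehyde (phenol deprotonated first with NaH) to give rac-(5-bromo-2-hydroxy-4-methoxyphenyl)[4-(triisopropylsilyloxy)phenyl]methanol F2. MnO2 in CH2Cl2 oxidizes the benzylic carbinol to (5-bromo-2-hydroxy-4-methoxyphenyl)[4-(triisopropylsilyloxy)phenyl]methanone F3. Iodide 4 is converted with Zn dust and LiCl in THF into {3-[4-(triisopropylsilyloxy)phenyl]propyl}zinc iodide F4. Negishi coupling of F4 with F3 (Pd(OAc)2, SPhos, THF, rt, slow addition of the zinc reagent, which tolerates the chelated phenol) should give 18, and the route continues with step 11.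

Step 9 (vinylketene acetal). γ-Deprotonation may be incomplete, silylation may occur on carbon, or the moisture-sensitive ketene acetal may hydrolyse back to the enoate while the salts are removed. Fallback, from β-keto ester 7 back to 18: the methyl enol ether is bypassed and the methyl group is put on after ring A exists. Ester 7 is silylated with TMSCl and Et3N to methyl 3-(trimethylsilyloxy)-7-[4-(triisopropylsilyloxy)phenyl]hept-2-enoate F5. LiN(i-Pr)2 and TMSCl at −78 °C convert F5 into 1-methoxy-1,3-bis(trimethylsilyloxy)-7-[4-(triisopropylsilyloxy)phenyl]hepta-1,3-diene F6, a Chan-type diene. F6 adds to ynone 14 with the same orientation to give the cyclohexadiene cycloadduct F7. Dilute acid work-up of F7 gives {2,4-dihydroxy-5-[3-(4-(triisopropylsilyloxy)phenyl)propyl]phenyl}[4-(triisopropylsilyloxy)phenyl]methanone F8. The hydroxyl para to the ketone is then methylated selectively with TMSCHN2, i-Pr2NEt, MeOH/MeCN, the ortho hydroxyl being held in the hydrogen bond to the carbonyl. This should give 18.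

Step 4 (dianion alkylation). The unactivated iodide may undergo elimination, the dianion may be quenched by proton transfer, or the product may be alkylated a second time.

**Further compounds**

F1 | step 10 | 4-(triisopropylsilyloxy)phenylmagnesium bromide | Br[Mg]c1ccc(O[Si](C(C)C)(C(C)C)C(C)C)cc1
F2 | step 10 | rac-(5-bromo-2-hydroxy-4-methoxyphenyl)[4-(triisopropylsilyloxy)phenyl]methanol | COc1cc(O)c(C(O)c2ccc(O[Si](C(C)C)(C(C)C)C(C)C)cc2)cc1Br
F3 | step 10 | (5-bromo-2-hydroxy-4-methoxyphenyl)[4-(triisopropylsilyloxy)phenyl]methanone | COc1cc(O)c(C(=O)c2ccc(O[Si](C(C)C)(C(C)C)C(C)C)cc2)cc1Br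
F4 | step 10 | {3-[4-(triisopropylsilyloxy)phenyl]propyl}zinc iodide | I[Zn]CCCc1ccc(O[Si](C(C)C)(C(C)C)C(C)C)cc1
F5 | step 9 | methyl 3-(trimethylsilyloxy)-7-[4-(triisopropylsilyloxy)phenyl]hept-2-enoate | COC(=O)C=C(O[Si](C)(C)C)CCCCc1ccc(O[Si](C(C)C)(C(C)C)C(C)C)cc1
F6 | step 9 | 1-methoxy-1,3-bis(trimethylsilyloxy)-7-[4-(triisopropylsilyloxy)phenyl]hepta-1,3-diene | COC(O[Si](C)(C)C)=CC(O[Si](C)(C)C)=CCCCc1ccc(O[Si](C(C)C)(C(C)C)C(C)C)cc1
F7 | step 9 | [6-methoxy-3-{3-[4-(triisopropylsilyloxy)phenyl]propyl}-4,6-bis(trimethylsilyloxy)cyclohexa-1,4-dien-1-yl][4-(triisopropylsilyloxy)phenyl]methanone | C[Si](C)(C)OC1=CC(OC)(O[Si](C)(C)C)C(C(=O)c2ccc(O[Si](C(C)C)(C(C)C)C(C)C)cc2)=CC1CCCc1ccc(O[Si](C(C)C)(C(C)C)C(C)C)cc1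
F8 | step 9 | {2,4-dihydroxy-5-[3-(4-(triisopropylsilyloxy)phenyl)propyl]phenyl}[4-(triisopropylsilyloxy)phenyl]methanone | Oc1cc(O)c(C(=O)c2ccc(O[Si](C(C)C)(C(C)C)C(C)C)cc2)cc1CCCc1ccc(O[Si](C(C)C)(C(C)C)C(C)C)cc1
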